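**Retrosynthetic overview**

1. Feature: ring C (O1, C2, C3, C4, C4a, C8a) is a pyranone whose C4a–C8a edge belongs to a resorcinol-patterned ring A (ring oxygen on C8a, free hydroxyl on C7), whose C3 carries ring B and whose C2 is a lone CH. It therefore divides into resorcinol, an arylacetic acid (CH2 becomes C3, CO2H becomes C4) and a one-carbon unit (C2).
2. Target 23 ⇐ chroman analogue 20 by late C3''–C4'' dehydrogenation of the dimethylpyran ring on the diacetate, because a chromene alkene would not tolerate the hot Lewis acid that builds ring C.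
3. 20 ⇐ arylacetic acid 14 + resorcinol 15 + DMF 16 in one flask: C4–C4a by acylation, then C2–C3 and O1–C2 by formylation and cyclisation.
4. 14 ⇐ bromochromene 8 (Pd coupling with a zinc ester enolate, saponification, one hydrogenation for C=C and benzyl); 8 ⇐ phenol 4 + 3-methylbut-2-enal 5; 4 ⇐ 5-bromo-2-hydroxy-3-methoxybenzaldehyde 1 by benzylation and Baeyer–Villiger oxidation.
5. Ring order: the dimethylpyran ring on ring B first (step 3), ring C last (step 7); rings A and B are bought as benzene rings.

Key step: step 7

Remark: the target has no stereocentre. O1–C8a denote rings A and C of the isoflavone; the pyran ring fused to ring B is described with chroman or chromene locants (doubly primed where the isoflavone is meant).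

**Route**

Step 1
Reactants: 1 5-bromo-2-hydroxy-3-methoxybenzaldehyde
Product: 2 2-(benzyloxy)-5-bromo-3-methoxybenzaldehyde
Conditions: BnBr, K2CO3, MeCN, reflux
Reagents that add atoms: benzyl bromide, BrCc1ccccc1
Why: Williamson etherification of the acidic ortho-hydroxy aldehyde; benzyl is chosen because it survives peracid, hot acetic acid and the zinc/palladium coupling and is removed in the same hydrogenation that later saturates the chromene.

Step 2
Reactants: 2 2-(benzyloxy)-5-bromo-3-methoxybenzaldehyde
Product: 4 2-(benzyloxy)-5-bromo-3-methoxyphenol, via aryl formate 3 (not isolated)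
Conditions: mCPBA, CH2Cl2, 0 °C to reflux; then MeOH, K2CO3 (cat.), rt
Reagents that add atoms: mCPBA (3-chloroperoxybenzoic acid), OOC(=O)c1cccc(Cl)c1
Why: Baeyer–Villiger oxidation of an ortho-alkoxybenzaldehyde (Dakin-type), in which the electron-rich aryl group migrates in preference to hydrogen to give formate 3, followed by base-catalysed methanolysis; oxidising the benzyl ether rather than the free salicylaldehyde gives a monophenol with one free ortho carbon instead of a catechol.

Step 3
Reactants: 4 2-(benzyloxy)-5-bromo-3-methoxyphenol; 5 3-methylbut-2-enal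
Product: 8 8-(benzyloxy)-5-bromo-7-methoxy-2,2-dimethyl-2H-chromene, via dioxaborin 6 (not isolated), via quinone methide 7 (not isolated)
Conditions: PhB(OH)2 (1 equiv), AcOH, toluene, reflux, Dean–Stark
Reagents that add atoms: none
Why: Phenylboronic acid-mediated phenol–enal chromene annulation: boron tethers the phenol oxygen to the aldehyde so that the C–C bond forms at the only free ortho carbon (para to the methoxy group), dioxaborin 6 fragments on heating to quinone methide 7, and oxa-6π electrocyclisation closes the pyran ring; no stereocentre results.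

Step 4
Reactants: 8 8-(benzyloxy)-5-bromo-7-methoxy-2,2-dimethyl-2H-chromene; 9 methyl bromoacetate
Product: 11 methyl [8-(benzyloxy)-7-methoxy-2,2-dimethyl-2H-chromen-5-yl]acetate, via zinc enolate 10 (not isolated)
Conditions: 9, Zn dust (TMSCl-activated), THF, 40 °C; then 8, Pd(dba)2 (cat.), P(t-Bu)3 (cat.), THF, rt to 50 °C
Reagents that add atoms: none
Why: Palladium-catalysed cross-coupling of an aryl bromide with a Reformatsky reagent (Negishi-type α-arylation of an ester) by oxidative addition to zerovalent palladium, transmetalation from zinc and reductive elimination; the bulky electron-rich phosphine suits an electron-rich, ortho-substituted bromide, and the weakly basic zinc enolate leaves the chromene and benzyl ether alone.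

Step 5
Reactants: 11 methyl [8-(benzyloxy)-7-methoxy-2,2-dimethyl-2H-chromen-5-yl]acetate
Product: 12 [8-(benzyloxy)-7-methoxy-2,2-dimethyl-2H-chromen-5-yl]acetic acid
Conditions: LiOH, THF–MeOH–H2O, rt; then 1 M HCl, 0 °C
Reagents that add atoms: lithium hydroxide, [Li+].[OH-]
Why: Ester saponification; the chromene and benzyl ether are inert to hydroxide, and hydrolysis precedes debenzylation so that the oxidation-prone 2,6-dioxygenated phenol is never exposed to aqueous base.

Step 6
Reactants: 12 [8-(benzyloxy)-7-methoxy-2,2-dimethyl-2H-chromen-5-yl]acetic acid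
Product: 14 (8-hydroxy-7-methoxy-2,2-dimethylchroman-5-yl)acetic acid, via benzyl ether 13 (not isolated)
Conditions: H2 (1 atm), 10% Pd/C, EtOAc–EtOH, rt
Reagents that add atoms: none
Why: Heterogeneous catalytic hydrogenation saturates the styrene-type C3=C4 bond of the chromene (giving 13) and hydrogenolyses the benzyl ether in the same operation; the arene, the methoxy group and the acid are untouched.

Step 7
Reactants: 14 (8-hydroxy-7-methoxy-2,2-dimethylchroman-5-yl)acetic acid; 15 resorcinol; 16 N,N-dimethylformamide
Product: 20 7-hydroxy-3-(8-hydroxy-7-methoxy-2,2-dimethylchroman-5-yl)-4H-chromen-4-one, via deoxybenzoin 17 (not isolated), via iminium salt 18 (not isolated), via enaminoketone 19 (not isolated)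
Conditions: 14, 15 (1.3 equiv), BF3·OEt2 (as solvent), 85 °C; cool to 10 °C; 16, then MsCl, 55 to 75 °C; aq. NaOAc work-up
Reagents that add atoms: none
Why: BF3 turns the carboxylic acid of 14 into an acylating species that attacks C4 of resorcinol (Friedel–Crafts acylation of the Nencki type, C4–C4a bond) to give deoxybenzoin 17, whose BF3-bound enol is then C-formylated at the benzylic methylene by iminium salt 18, formed from DMF and MsCl (C2–C3 bond), giving enaminoketone 19. The ortho hydroxyl of ring A adds to the aminomethylene carbon and dimethylamine leaves (O1–C2 bond), so ring C closes by a 6-endo-trig conjugate addition–elimination on a vinylogous amide. The closest known reaction is exactly this one-pot deoxybenzoin route from a phenol and an arylacetic acid to a 7-hydroxyisoflavone, which tolerates free phenols and aryl methyl ethers. No stereocentre is formed. The step needs acylation at C4 of resorcinol and not at C2 or on ring B: C4 is para to one hydroxyl, ortho to the other and unhindered, C2 is squeezed between two hydroxyls, and the single free CH of ring B (chroman C6) is flanked by the methoxy group and the side chain, with resorcinol used in excess. The saturated chroman has no acid-labile alkene and its tertiary aryl ether can only reclose if it opens, which is why the double bond is added later.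

Step 8
Reactants: 20 7-hydroxy-3-(8-hydroxy-7-methoxy-2,2-dimethylchroman-5-yl)-4H-chromen-4-one
Product: 21 3-(8-acetoxy-7-methoxy-2,2-dimethylchroman-5-yl)-4-oxo-4H-chromen-7-yl acetate
Conditions: Ac2O, pyridine, DMAP (cat.), CH2Cl2, 0 °C to rt
Reagents that add atoms: acetic anhydride, CC(=O)OC(C)=O
Why: DMAP-catalysed O-acetylation of both phenols; the electron-rich chroman 8-hydroxyl in particular would be oxidised by DDQ if left free.

Step 9
Reactants: 21 3-(8-acetoxy-7-methoxy-2,2-dimethylchroman-5-yl)-4-oxo-4H-chromen-7-yl acetate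
Product: 22 3-(8-acetoxy-7-methoxy-2,2-dimethyl-2H-chromen-5-yl)-4-oxo-4H-chromen-7-yl acetate
Conditions: DDQ (2 equiv), 1,4-dioxane, reflux
Reagents that add atoms: none
Why: DDQ dehydrogenation of a 2,2-dimethylchroman to the 2H-chromene: hydride abstraction from benzylic C4 gives a cation stabilised by the para methoxy group and the ortho ring oxygen, and loss of the C3 proton gives the alkene; the chromone and the acetates are inert to DDQ.

Step 10
Reactants: 22 3-(8-acetoxy-7-methoxy-2,2-dimethyl-2H-chromen-5-yl)-4-oxo-4H-chromen-7-yl acetate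
Product: 23 7-hydroxy-3-(8-hydroxy-7-methoxy-2,2-dimethyl-2H-chromen-5-yl)-4H-chromen-4-one
Conditions: K2CO3 (2 equiv), MeOH, 0 °C to rt, argon; then 1 M HCl
Reagents that add atoms: none
Why: Base-mediated transesterification (methanolysis) of the two aryl acetates; cold carbonate in methanol is mild enough for the chromone ring C and the chromene, and argon protects the liberated electron-rich phenol.

**Compound list**

1 | 5-bromo-2-hydroxy-3-methoxybenzaldehyde | COc1cc(Br)cc(C=O)c1O | starting material
2 | 2-(benzyloxy)-5-bromo-3-methoxybenzaldehyde | COc1cc(Br)cc(C=O)c1OCc1ccccc1 | intermediate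
3 | 2-(benzyloxy)-5-bromo-3-methoxyphenyl formate (formed in the flask, not isolated) | COc1cc(Br)cc(OC=O)c1OCc1ccccc1 | intermediate
4 | 2-(benzyloxy)-5-bromo-3-methoxyphenol | COc1cc(Br)cc(O)c1OCc1ccccc1 | intermediate
5 | 3-methylbut-2-enal | CC(C)=CC=O | starting material
6 | 8-(benzyloxy)-5-bromo-7-methoxy-4-(2-methylprop-1-en-1-yl)-2-phenyl-4H-1,3,2-benzodioxaborinine, racemic (formed in the flask, not isolated) | COc1cc(Br)c2C(C=C(C)C)OB(c3ccccc3)Oc2c1OCc1ccccc1 | intermediate
7 | 2-(benzyloxy)-5-bromo-3-methoxy-6-(3-methylbut-2-en-1-ylidene)cyclohexa-2,4-dien-1-one, side chain syn to the carbonyl (formed in the flask, not isolated) | BrC1=CC(OC)=C(OCc2ccccc2)C(=O)/C1=C\C=C(C)C | intermediate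
8 | 8-(benzyloxy)-5-bromo-7-methoxy-2,2-dimethyl-2H-chromene | COc1cc(Br)c2C=CC(C)(C)Oc2c1OCc1ccccc1 | intermediate
9 | methyl bromoacetate | COC(=O)CBr | starting material
10 | methyl (bromozincio)acetate, Reformatsky reagent (formed in the flask, not isolated) | COC(=O)C[Zn]Br | intermediate
11 | methyl [8-(benzyloxy)-7-methoxy-2,2-dimethyl-2H-chromen-5-yl]acetate | COC(=O)Cc1cc(OC)c(OCc2ccccc2)c2OC(C)(C)C=Cc12 | intermediate
12 | [8-(benzyloxy)-7-methoxy-2,2-dimethyl-2H-chromen-5-yl]acetic acid | OC(=O)Cc1cc(OC)c(OCc2ccccc2)c2OC(C)(C)C=Cc12 | intermediate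
13 | [8-(benzyloxy)-7-methoxy-2,2-dimethylchroman-5-yl]acetic acid (formed in the flask, not isolated) | OC(=O)Cc1cc(OC)c(OCc2ccccc2)c2OC(C)(C)CCc12 | intermediate
14 | (8-hydroxy-7-methoxy-2,2-dimethylchroman-5-yl)acetic acid | COc1cc(CC(=O)O)c2CCC(C)(C)Oc2c1O | intermediate
15 | resorcinol | Oc1cccc(O)c1 | starting material
16 | N,N-dimethylformamide | CN(C)C=O | starting material
17 | 1-(2,4-dihydroxyphenyl)-2-(8-hydroxy-7-methoxy-2,2-dimethylchroman-5-yl)ethan-1-one (formed in the flask, not isolated) | COc1cc(CC(=O)c2ccc(O)cc2O)c2CCC(C)(C)Oc2c1O | intermediate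
18 | N,N-dimethyl[(methanesulfonyloxy)methylidene]ammonium chloride (formed in the flask, not isolated) | C[N+](C)=COS(C)(=O)=O.[Cl-] | intermediate
19 | 1-(2,4-dihydroxyphenyl)-3-(dimethylamino)-2-(8-hydroxy-7-methoxy-2,2-dimethylchroman-5-yl)prop-2-en-1-one, alkene geometry not fixed as either isomer cyclises (formed in the flask, not isolated) | COc1cc(C(=CN(C)C)C(=O)c2ccc(O)cc2O)c2CCC(C)(C)Oc2c1O | intermediate
20 | 7-hydroxy-3-(8-hydroxy-7-methoxy-2,2-dimethylchroman-5-yl)-4H-chromen-4-one | COc1cc(-c2coc3cc(O)ccc3c2=O)c2CCC(C)(C)Oc2c1O | intermediate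
21 | 3-(8-acetoxy-7-methoxy-2,2-dimethylchroman-5-yl)-4-oxo-4H-chromen-7-yl acetate | COc1cc(-c2coc3cc(OC(C)=O)ccc3c2=O)c2CCC(C)(C)Oc2c1OC(C)=O | intermediate
22 | 3-(8-acetoxy-7-methoxy-2,2-dimethyl-2H-chromen-5-yl)-4-oxo-4H-chromen-7-yl acetate | COc1cc(-c2coc3cc(OC(C)=O)ccc3c2=O)c2C=CC(C)(C)Oc2c1OC(C)=O | intermediate
23 | 7-hydroxy-3-(8-hydroxy-7-methoxy-2,2-dimethyl-2H-chromen-5-yl)-4H-chromen-4-one | COc1cc(-c2coc3cc(O)ccc3c2=O)c2c(c1O)OC(C)(C)C=C2 | target

**Count**

Total steps: 10. Longest linear sequence: 10 steps (1 to 23).

**Steps most likely to fail**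

Step 7. The acylation may be diverted into self-condensation of the electron-rich ring B acid, or the C-formylation of the deoxybenzoin may stall, so that little of 20 is formed. The fallback sets out from bromochromene 8 and makes the C3–ring B bond instead of the C4–C4a bond. Palladium-catalysed ketone α-arylation (Pd2(dba)3, Xantphos, NaOt-Bu, toluene, 80 °C) of purchased 1-[2,4-bis(benzyloxy)phenyl]ethan-1-one F1 with 8 should give 1-[2,4-bis(benzyloxy)phenyl]-2-[8-(benzyloxy)-7-methoxy-2,2-dimethyl-2H-chromen-5-yl]ethan-1-one F2. Hydrogenation (H2, 10% Pd/C, EtOAc) should remove the three benzyl groups and saturate the chromene. The fallback comes back to the route at 17, now isolated, which is closed to 20 by the DMF/MsCl/BF3·OEt2 stage of step 7 alone.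

Step 9. Hydride abstraction may be slow at the benzylic carbon, which is crowded by the neighbouring isoflavonyl group and sits on a ring made less electron-rich by the acetate, and forcing conditions may lead to over-oxidation. The fallback sets out from 21 and uses radical chemistry instead. Benzylic bromination (NBS, AIBN, PhCF3, reflux) should give racemic 3-(8-acetoxy-4-bromo-7-methoxy-2,2-dimethylchroman-5-yl)-4-oxo-4H-chromen-7-yl acetate F3. Dehydrobromination (DBU, toluene, 80 °C) then comes back to the route at 22.

Step 3. Ortho C-alkylation next to the bromine may be slow, leaving the enal to self-condense. The fallback sets out from 4 and builds the pyran ring by a sigmatropic route. O-Alkylation with 3-chloro-3-methylbut-1-yne (K2CO3, KI, acetone, reflux) should give 2-(benzyloxy)-5-bromo-1-methoxy-3-[(2-methylbut-3-yn-2-yl)oxy]benzene F4. Heating in N,N-diethylaniline at 190 °C should trigger propargyl Claisen rearrangement, 1,5-hydrogen shift to the same quinone methide 7 and oxa-6π electrocyclisation, coming back to the route at 8.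

**Further compounds**

F1 | step 7 | 1-[2,4-bis(benzyloxy)phenyl]ethan-1-one (purchased) | CC(=O)c1ccc(OCc2ccccc2)cc1OCc1ccccc1
F2 | step 7 | 1-[2,4-bis(benzyloxy)phenyl]-2-[8-(benzyloxy)-7-methoxy-2,2-dimethyl-2H-chromen-5-yl]ethan-1-one | COc1cc(CC(=O)c2ccc(OCc3ccccc3)cc2OCc2ccccc2)c2C=CC(C)(C)Oc2c1OCc1ccccc1
F3 | step 9 | 3-(8-acetoxy-4-bromo-7-methoxy-2,2-dimethylchroman-5-yl)-4-oxo-4H-chromen-7-yl acetate, racemic | COc1cc(-c2coc3cc(OC(C)=O)ccc3c2=O)c2C(Br)CC(C)(C)Oc2c1OC(C)=O
F4 | step 3 | 2-(benzyloxy)-5-bromo-1-methoxy-3-[(2-methylbut-3-yn-2-yl)oxy]benzene | COc1cc(Br)cc(OC(C)(C)C#C)c1OCc1ccccc1
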